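Monomer in chains and monomer not in chains always add up to the whole charge, so I reckoned with the fraction left, the part of the charge not in chains, and not with the fraction made.

all flasks: free monomer 10 mM

| flask | pre-initiator | remark | time |
|---|---|---|---|
| south-east | 0.63 mM | run made earlier |  |
| west | 1.6 mM | run made earlier |  |
| amber | 0.99 mM |  | 10 d |
| blue | 2.0 mM |  | 10 d |

| run | time / d | monomer in chains / % |
|---|---|---|
| south-east | 0.625 | 18.0 |
| south-east | 0.833 | 21.7 |
| south-east | 1.67 | 31.8 |
| south-east | 2.50 | 36.6 |
| south-east | 4.00 | 41.2 |
| south-east | 8.00 | 41.5 |
| west | 0.625 | 34.4 |
| west | 0.833 | 35.7 |
| west | 1.67 | 41.1 |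
| west | 2.50 | 44.3 |
| west | 4.00 | 41.9 |
| west | 8.00 | 42.2 |

(scatter of a reading: 0.5 percentage points)

- the average divides the monomer in chains by the number of chains begun, living and dead together
- what was read earlier has a scatter of 0.5 percentage points, one standard deviation
- the earlier runs do not show the number of chains; that part of a forecast is a guess

- which of the two ends with the longer chains by the average number of monomer units in a chain (chains begun, living or dead) ("neither" if they lie within 10 %) (amber / blue / neither)
- average number of monomer units in a chain (chains begun, living or dead) at the end, amber
- average number of monomer units in a chain (chains begun, living or dead) at the end, blue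

I solved two extreme flasks in my head. In the first, growth ran one way, the fraction left fell towards zero, and one chain per pre-initiator gave 10.1 units for amber and 5.00 for blue. In the second, adding and taking off monomer came to a balance, and pre-initiator changed the pace but not the level.

The readings sided with the second. The last readings of both runs averaged a fraction left of 58.3 %, the plateau fraction, a reading of whatever was not in chains, which I took to mark the equilibrium monomer level of a reversible polymerisation, and the final readings differed by 0.7 percentage points, though west had more pre-initiator than south-east.

The south-east run closed its gap to that level at 0.861 d⁻¹, a half-time of 0.805 d. That run had less pre-initiator than amber or blue, and 10 d is far longer than this half-time, so I put both flasks at the balance. With the guessed chain count, I reckoned 4.21 for amber and 2.08 for blue, so amber came out longer.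

The forecast said amber, with 4.2 and 2.1, on the ground: “Both earlier runs level off at about 42% of the charge, despite a 2.5-fold difference in pre-initiator”.

    monomer in chains + living end → free monomer + living end, rate k1*[living end] as long as [monomer in chains] is above zero (k = 7.30 × 10⁻⁵ s⁻¹)
    free monomer + living end → monomer in chains + living end, rate k2*[living end]*[free monomer] (k = 0.0130 M⁻¹ s⁻¹)
    pre-initiator → initiator (k = 2.70 × 10⁻⁴ s⁻¹)
    free monomer + initiator → living end + monomer in chains (k = 0.0420 M⁻¹ s⁻¹)
    monomer in chains → over-reaction product (k = 7.30 × 10⁻⁸ s⁻¹)

The flask gave amber, with 4.18 against 2.06. At 10.0 d amber held 0.990 mM of living end and blue 2.00 mM, with pre-initiator at 0 % in both. At that time the part of amber not in chains was 56.1 % free monomer and 2.48 % over-reaction product. Amber's length had stood at 4.15 at 2.50 d and 4.30 at 5.00 d.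

Take a neighbour flask, blue with 40 mM of free monomer. Holding the amount not in chains at its plateau value gives a fraction left of 14.6 % and 17.1 units per chain. The computed flask ended at 16.2, with 14 % of its charge free and 5.02 % as over-reaction product.

The runs were computed from invented constants; the scatter is artificial.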